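**Retrosynthetic overview** (chain atoms are counted C1'–C10' from the cyclohexane ring to the butenolide)
1. Butenolide ⇐ γ-hydroxybutenolide ⇐ 3-alkylfuran: [4+2] cycloaddition of singlet oxygen, base-induced endoperoxide opening, then NaBH4 reduction–lactonisation.
2. C1'–C2' bond ⇐ copper-catalysed coupling of the Grignard reagent of (S)-γ-cyclogeranyl bromide with an (E,E)-allylic bromide; the only stereocentre is bought in (S)-γ-cyclogeraniol and never touched.
3. Allylic bromide ⇐ dendrolasin by SeO2 oxidation of the terminal (E)-methyl group; both (E)-trisubstituted alkenes come unchanged from (E)-geranylacetone.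
4. Furan ring ⇐ Diels–Alder/retro-Diels–Alder reaction of 4-phenyloxazole with the terminal alkyne made from geranylacetone.
5. Ring order: cyclohexane ring bought; the five-membered oxygen heterocycle is built by cycloaddition (step 2) and taken to the butenolide last (steps 7–8).

Assumption: (S)-γ-cyclogeraniol of high enantiomeric purity is treated as a purchasable terpenoid starting material; it supplies the only stereocentre, and no step touches it.

**Route**

Step 1
Reactants: 1 (5E)-6,10-dimethylundeca-5,9-dien-2-one ((E)-geranylacetone)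
Product: 3 (5E)-6,10-dimethylundeca-5,9-dien-1-yne, via enol phosphate 2 (not isolated)
Conditions: LiN(iPr)2 (1.05 equiv), THF, −78 °C; ClP(O)(OEt)2, −78 °C → rt; then LiN(iPr)2 (2.3 equiv), THF, −78 °C → rt; aq. NH4Cl
Reagents that add atoms: none
Why: Negishi's one-pot methyl ketone → terminal alkyne conversion (kinetic deprotonation at the methyl group, O-phosphorylation, base-induced β-elimination of the enol phosphate) leaves the (E)-trisubstituted alkene untouched and creates no stereocentre.

Step 2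
Reactants: 3 (5E)-6,10-dimethylundeca-5,9-dien-1-yne; 4 4-phenyl-1,3-oxazole
Product: 6 3-[(3E)-4,8-dimethylnona-3,7-dien-1-yl]furan (dendrolasin), via oxazole–alkyne cycloadduct 5 (not isolated)
Conditions: 4 (1.3 equiv), neat, sealed tube, 220 °C, 16 h
Reagents that add atoms: none
Why: Hetero-Diels–Alder [4+2] cycloaddition of the oxazole across the unactivated alkyne, followed by retro-[4+2] loss of benzonitrile, builds the furan ring, and because C2 and C5 of the oxazole are unsubstituted both regioisomeric adducts give the same 3-alkylfuran.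

Step 3
Reactants: 6 dendrolasin
Product: 7 (2E,6E)-9-(furan-3-yl)-2,6-dimethylnona-2,6-dien-1-ol (neotorreyol)
Conditions: SeO2 (0.2 equiv), tBuOOH (70% aq., 2.5 equiv), salicylic acid (0.1 equiv), CH2Cl2, 0 °C → rt; stopped at partial conversion, 6 recycled
Reagents that add atoms: tert-butyl hydroperoxide, CC(C)(C)OO
Why: Sharpless SeO2/tBuOOH allylic oxidation (ene reaction, then [2,3]-sigmatropic shift of the allylseleninic acid) hydroxylates the (E)-methyl of the terminal trisubstituted alkene, so the new CH2OH is trans to the chain.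

Step 4
Reactants: 7 neotorreyol
Product: 8 3-[(3E,7E)-9-bromo-4,8-dimethylnona-3,7-dien-1-yl]furan
Conditions: CBr4, PPh3, CH2Cl2, −20 → 0 °C; used at once
Reagents that add atoms: carbon tetrabromide, BrC(Br)(Br)Br
Why: Appel bromination converts the primary allylic alcohol to the bromide by SN2 at CH2 under neutral conditions, without allylic transposition, E/Z loss or acid that would harm the furan.

Step 5
Reactants: 9 [(1S)-2,2-dimethyl-6-methylidenecyclohexyl]methanol ((S)-γ-cyclogeraniol)
Product: 10 (2S)-2-(bromomethyl)-1,1-dimethyl-3-methylidenecyclohexane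
Conditions: CBr4, PPh3, CH2Cl2, 0 °C → rt
Reagents that add atoms: carbon tetrabromide, BrC(Br)(Br)Br
Why: Appel reaction (SN2 at the primary CH2) gives the bromide; the neighbouring stereocentre is not a reacting centre and keeps its (S) configuration.

Step 6
Reactants: 10 (2S)-2-(bromomethyl)-1,1-dimethyl-3-methylidenecyclohexane; 8 3-[(3E,7E)-9-bromo-4,8-dimethylnona-3,7-dien-1-yl]furan
Product: 12 3-[(3E,7E)-10-[(1S)-2,2-dimethyl-6-methylidenecyclohexyl]-4,8-dimethyldeca-3,7-dien-1-yl]furan, via Grignard reagent 11 (not isolated)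
Conditions: Mg turnings, THF, 40 °C; then 8, Li2CuCl4 (5 mol %), THF, −78 → 0 °C
Reagents that add atoms: none
Why: Copper-catalysed α-selective (SN2) cross-coupling of a primary alkyl Grignard reagent with a primary allylic bromide (Fouquet–Schlosser type) forms the C1'–C2' bond with retention of the E geometry, and the stereocentre β to magnesium is not involved.

Step 7
Reactants: 12 3-[(3E,7E)-10-[(1S)-2,2-dimethyl-6-methylidenecyclohexyl]-4,8-dimethyldeca-3,7-dien-1-yl]furan
Product: 14 5-hydroxy-4-[(3E,7E)-10-[(1S)-2,2-dimethyl-6-methylidenecyclohexyl]-4,8-dimethyldeca-3,7-dien-1-yl]furan-2(5H)-one, via furan endoperoxide 13 (not isolated)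
Conditions: O2, hν (visible), 5,10,15,20-tetraphenylporphyrin (cat.), iPr2NEt, CH2Cl2, −78 °C; then warm to rt
Reagents that add atoms: dioxygen, O=O
Why: [4+2] cycloaddition of singlet oxygen to the furan (much faster at −78 °C than the ene reaction of the isolated alkenes) gives the endoperoxide, and the hindered amine removes the bridgehead proton remote from the alkyl group (Kornblum–DeLaMare-type opening), giving the 4-alkyl-5-hydroxybutenolide regioselectively with an uncontrolled, transient hemiacetal centre.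

Step 8
Reactants: 14 5-hydroxy-4-[(3E,7E)-10-[(1S)-2,2-dimethyl-6-methylidenecyclohexyl]-4,8-dimethyldeca-3,7-dien-1-yl]furan-2(5H)-one
Product: 16 4-[(3E,7E)-10-[(1S)-2,2-dimethyl-6-methylidenecyclohexyl]-4,8-dimethyldeca-3,7-dien-1-yl]furan-2(5H)-one, via Z-hydroxy acid 15 (not isolated)
Conditions: NaBH4, EtOH/THF, 0 °C; then 1 M HCl, rt
Reagents that add atoms: none
Why: NaBH4 reduces the aldehyde of the ring-opened (Z)-4-oxo-2-enoate form of the hydroxybutenolide and acidification lactonises the (Z)-γ-hydroxy acid, which removes the hemiacetal centre and leaves the bought (S) centre as the only stereocentre.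

**Compound list**
1 | (5E)-6,10-dimethylundeca-5,9-dien-2-one ((E)-geranylacetone) | CC(=O)CC/C=C(\C)CCC=C(C)C | starting material
2 | diethyl (5E)-6,10-dimethylundeca-1,5,9-trien-2-yl phosphate | C=C(CC/C=C(\C)CCC=C(C)C)OP(=O)(OCC)OCC | intermediate
3 | (5E)-6,10-dimethylundeca-5,9-dien-1-yne | C#CCC/C=C(\C)CCC=C(C)C | intermediate
4 | 4-phenyl-1,3-oxazole | c1ccc(cc1)-c1cocn1 | starting material
5 | 5-[(3E)-4,8-dimethylnona-3,7-dien-1-yl]-3-phenyl-7-oxa-2-azabicyclo[2.2.1]hepta-2,5-diene (racemic; the 6-alkyl regioisomer forms as well and collapses to the same furan) | CC(C)=CCC/C(C)=C/CCC1=CC2N=C(c3ccccc3)C1O2 | intermediate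
6 | 3-[(3E)-4,8-dimethylnona-3,7-dien-1-yl]furan (dendrolasin) | CC(C)=CCC/C(C)=C/CCc1ccoc1 | intermediate
7 | (2E,6E)-9-(furan-3-yl)-2,6-dimethylnona-2,6-dien-1-ol (neotorreyol) | OC/C(C)=C/CC/C(C)=C/CCc1ccoc1 | intermediate
8 | 3-[(3E,7E)-9-bromo-4,8-dimethylnona-3,7-dien-1-yl]furan | BrC/C(C)=C/CC/C(C)=C/CCc1ccoc1 | intermediate
9 | [(1S)-2,2-dimethyl-6-methylidenecyclohexyl]methanol ((S)-γ-cyclogeraniol) | C=C1CCCC(C)(C)[C@@H]1CO | starting material
10 | (2S)-2-(bromomethyl)-1,1-dimethyl-3-methylidenecyclohexane | C=C1CCCC(C)(C)[C@@H]1CBr | intermediate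
11 | {[(1S)-2,2-dimethyl-6-methylidenecyclohexyl]methyl}magnesium bromide | C=C1CCCC(C)(C)[C@@H]1C[Mg]Br | intermediate
12 | 3-[(3E,7E)-10-[(1S)-2,2-dimethyl-6-methylidenecyclohexyl]-4,8-dimethyldeca-3,7-dien-1-yl]furan | C=C1CCCC(C)(C)[C@@H]1CC/C(C)=C/CC/C(C)=C/CCc1ccoc1 | intermediate
13 | 5-[(3E,7E)-10-[(1S)-2,2-dimethyl-6-methylidenecyclohexyl]-4,8-dimethyldeca-3,7-dien-1-yl]-2,3,7-trioxabicyclo[2.2.1]hept-5-ene | C=C1CCCC(C)(C)[C@@H]1CC/C(C)=C/CC/C(C)=C/CCC1=CC2OOC1O2 | intermediate
14 | 5-hydroxy-4-[(3E,7E)-10-[(1S)-2,2-dimethyl-6-methylidenecyclohexyl]-4,8-dimethyldeca-3,7-dien-1-yl]furan-2(5H)-one (both C5 epimers) | C=C1CCCC(C)(C)[C@@H]1CC/C(C)=C/CC/C(C)=C/CCC1=CC(=O)OC1O | intermediate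
15 | (2Z,6E,10E)-3-(hydroxymethyl)-7,11-dimethyl-13-[(1S)-2,2-dimethyl-6-methylidenecyclohexyl]trideca-2,6,10-trienoic acid (present as its sodium salt) | C=C1CCCC(C)(C)[C@@H]1CC/C(C)=C/CC/C(C)=C/CC/C(CO)=C/C(=O)O | intermediate
16 | 4-[(3E,7E)-10-[(1S)-2,2-dimethyl-6-methylidenecyclohexyl]-4,8-dimethyldeca-3,7-dien-1-yl]furan-2(5H)-one | C=C1CCCC(C)(C)[C@@H]1CC/C(C)=C/CC/C(C)=C/CCC1=CC(=O)OC1 | target

**Totals**
Total step count: 8. Longest linear sequence: 7 steps (1 → 3 → 6 → 7 → 8 → 12 → 14 → 16); step 5 is the one-step side branch.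

**Steps most likely to fail, with fallbacks**

Step 3 (SeO2 oxidation in the presence of the furan and a second trisubstituted alkene: modest yield, site selectivity, furan erosion). Fallback: the allylic oxidation is moved in front of the heterocycle. Setting out from 3, SeO2 (cat.)/tBuOOH on the furan-free enyne gives (2E,6E)-2,6-dimethylundeca-2,6-dien-10-yn-1-ol F1. This is heated with 4 (neat, 220 °C) and passes through the cycloadduct (2E,6E)-2,6-dimethyl-9-(3-phenyl-7-oxa-2-azabicyclo[2.2.1]hepta-2,5-dien-5-yl)nona-2,6-dien-1-ol F2, which loses benzonitrile; the sequence comes back to the route at 7.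

Step 6 (formation of the hindered homoallylic Grignard reagent and α/γ selectivity of the allylic coupling). Fallback: a sulfone alkylation–desulfonylation replaces the organomagnesium coupling. Setting out from 10, PhSO2Na (Bu4NI cat., DMF, 80 °C) gives {[(1S)-2,2-dimethyl-6-methylidenecyclohexyl]methanesulfonyl}benzene F3. Its lithio anion (n-BuLi, THF, −78 °C) is alkylated by 8 to give 3-[(3E,7E)-10-(benzenesulfonyl)-10-[(1S)-2,2-dimethyl-6-methylidenecyclohexyl]-4,8-dimethyldeca-3,7-dien-1-yl]furan F4. Sodium amalgam (Na/Hg, Na2HPO4, MeOH, −20 °C) removes the sulfonyl group, and the sequence comes back to the route at 12.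

Step 7 (competition of the singlet-oxygen ene reaction at the two trisubstituted alkenes, and regiochemistry of endoperoxide opening). Fallback: the furan is oxidised without singlet oxygen. Setting out from 12, C–H borylation at the unhindered α-position ([Ir(OMe)(cod)]2, 4,4'-di-tert-butyl-2,2'-bipyridine, bis(pinacolato)diboron, hexane, rt) gives 2-{4-[(3E,7E)-10-[(1S)-2,2-dimethyl-6-methylidenecyclohexyl]-4,8-dimethyldeca-3,7-dien-1-yl]furan-2-yl}-4,4,5,5-tetramethyl-1,3,2-dioxaborolane F5. Oxidation with NaBO3·4H2O (THF/H2O, rt) gives the 2-hydroxyfuran, which tautomerises to the butenolide; the sequence comes back to the route directly at 16, bypassing 14 and step 8.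

**Further compounds**
F1 | step 3 | (2E,6E)-2,6-dimethylundeca-2,6-dien-10-yn-1-ol | OC/C(C)=C/CC/C(C)=C/CCC#C
F2 | step 3 | (2E,6E)-2,6-dimethyl-9-(3-phenyl-7-oxa-2-azabicyclo[2.2.1]hepta-2,5-dien-5-yl)nona-2,6-dien-1-ol | OC/C(C)=C/CC/C(C)=C/CCC1=CC2N=C(c3ccccc3)C1O2
F3 | step 6 | {[(1S)-2,2-dimethyl-6-methylidenecyclohexyl]methanesulfonyl}benzene | C=C1CCCC(C)(C)[C@@H]1CS(=O)(=O)c1ccccc1
F4 | step 6 | 3-[(3E,7E)-10-(benzenesulfonyl)-10-[(1S)-2,2-dimethyl-6-methylidenecyclohexyl]-4,8-dimethyldeca-3,7-dien-1-yl]furan (both epimers at the sulfonyl carbon) | C=C1CCCC(C)(C)[C@@H]1C(C/C(C)=C/CC/C(C)=C/CCc1ccoc1)S(=O)(=O)c1ccccc1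
F5 | step 7 | 2-{4-[(3E,7E)-10-[(1S)-2,2-dimethyl-6-methylidenecyclohexyl]-4,8-dimethyldeca-3,7-dien-1-yl]furan-2-yl}-4,4,5,5-tetramethyl-1,3,2-dioxaborolane | C=C1CCCC(C)(C)[C@@H]1CC/C(C)=C/CC/C(C)=C/CCc1coc(B2OC(C)(C)C(C)(C)O2)c1
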